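Both prenyl groups are disconnected at their benzylic bonds, C1''–C2'' on C8 (ring A) and C1'''–C2''' on C5' (ring B). Each benzylic carbon lies ortho to a phenolic oxygen (O7, O4') and can therefore serve as the exocyclic carbon of an o-quinone methide. In one operation, base strips the aryl acetates of a flavone pentaacetate, both benzylic acetates are expelled, and each methide takes a 2-methylprop-1-enyl group from boron. The precursor is a 3'-O-MOM luteolin carrying acetoxymethyl groups at C8 and C5' and acetates on O5, O7 and O4', assembled from 5-bromo-o-vanillin and phloroacetophenone.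

Key step: step 9

Assumption (chemistry): the target has no stereocentre and no stereogenic double bond, so it is one achiral compound and no step needs stereocontrol; in precursor 13, O5 is acetylated as well, because exhaustive acetylation is more dependable than sparing the chelated 5-OH, and this acetate is lost under the base of step 9.

Step 1
Reactants: 1 5-bromo-2-hydroxy-3-methoxybenzaldehyde (5-bromo-o-vanillin)
Product: 2 5-bromo-2,3-dihydroxybenzaldehyde
Conditions: BBr3 (2.5 equiv), CH2Cl2, −78 °C → rt; then H2O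
Reagents that add atoms: none
Why: Lewis-acid O-demethylation of an aryl methyl ether with BBr3, to which the aldehyde and the aryl bromide are inert at this temperature.

Step 2
Reactants: 2 5-bromo-2,3-dihydroxybenzaldehyde
Product: 3 5-bromo-3-(hydroxymethyl)benzene-1,2-diol
Conditions: NaBH4 (1.5 equiv), MeOH/THF, 0 °C; aq. citric acid to pH 5
Reagents that add atoms: none
Why: Borohydride reduction of an aryl aldehyde, which at 0 °C should stop cleanly at the salicyl alcohol.

Step 3
Reactants: 3 5-bromo-3-(hydroxymethyl)benzene-1,2-diol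
Product: 4 6-bromo-2,2-dimethyl-4H-1,3-benzodioxin-8-ol
Conditions: 2,2-dimethoxypropane (3 equiv), TsOH·H2O (5 mol %), acetone, rt
Reagents that add atoms: 2,2-dimethoxypropane, COC(C)(C)OC
Why: Acid-catalysed transketalisation in which the primary benzylic alcohol exchanges first and closes onto the neighbouring phenol to the six-membered benzodioxine, whereas a catechol acetonide needs forcing dehydrating conditions, so the future O3' should stay free.

Step 4
Reactants: 4 6-bromo-2,2-dimethyl-4H-1,3-benzodioxin-8-ol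
Product: 5 6-bromo-8-(methoxymethoxy)-2,2-dimethyl-4H-1,3-benzodioxine
Conditions: MOMCl (1.5 equiv), i-Pr2NEt (2 equiv), CH2Cl2, 0 °C → rt
Reagents that add atoms: chloromethyl methyl ether, COCCl
Why: Williamson-type O-alkylation of the only free hydroxyl group, which fixes the MOM ether on the future O3' without any regiochemical question.

Step 5
Reactants: 5 6-bromo-8-(methoxymethoxy)-2,2-dimethyl-4H-1,3-benzodioxine
Product: 7 8-(methoxymethoxy)-2,2-dimethyl-4H-1,3-benzodioxine-6-carboxylic acid, via aryllithium 6 (not isolated)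
Conditions: n-BuLi (1.05 equiv), THF, −78 °C; CO2 (g); 1 M HCl to pH 4, 0 °C
Reagents that add atoms: carbon dioxide, O=C=O
Why: Bromine–lithium exchange followed by carboxylation, with ketal and MOM ether inert to the organolithium and the short lifetime at −78 °C preventing migration of lithium to the position ortho to the MOM ether.

Step 6
Reactants: 7 8-(methoxymethoxy)-2,2-dimethyl-4H-1,3-benzodioxine-6-carboxylic acid; 8 2,4,6-trihydroxyacetophenone
Product: 11 5,7-dihydroxy-2-[4-hydroxy-3-(hydroxymethyl)-5-(methoxymethoxy)phenyl]-4H-chromen-4-one, via acid chloride 9 (not isolated), via diketone 10 (not isolated)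
Conditions: 7, 1-chloro-N,N,2-trimethylprop-1-en-1-amine (1.1 equiv), CH2Cl2, 0 °C → rt; add to 8/LiHMDS (4.2 equiv), THF, −78 °C → rt; then AcOH/H2O (4:1), 65 °C
Reagents that add atoms: none
Why: Claisen-type C-acylation of the polylithiated acetophenone enolate by the acid chloride (made under neutral conditions so that ketal and MOM ether survive) should give the 1,3-diketone, whose 2-hydroxyflavanone form loses water in warm aqueous acetic acid (flavone cyclodehydration) while the acetonide is hydrolysed, both events running through stabilised tertiary oxocarbenium ions that form far more readily than the ion from the formaldehyde acetal at O3'.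

Step 7
Reactants: 11 5,7-dihydroxy-2-[4-hydroxy-3-(hydroxymethyl)-5-(methoxymethoxy)phenyl]-4H-chromen-4-one
Product: 12 8-[(dimethylamino)methyl]-5,7-dihydroxy-2-[4-hydroxy-3-(hydroxymethyl)-5-(methoxymethoxy)phenyl]-4H-chromen-4-one
Conditions: Me2NCH2NMe2 (1.1 equiv), 1,4-dioxane, 60 °C
Reagents that add atoms: N,N,N',N'-tetramethylmethanediamine, CN(C)CN(C)C
Why: Phenolic Mannich reaction in which the iminium ion should attack C8, the most nucleophilic carbon of a 5,7-dihydroxyflavone, while ring B has no free position ortho or para to O4' and one equivalent of reagent limits a second aminomethylation at C6.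

Step 8
Reactants: 12 8-[(dimethylamino)methyl]-5,7-dihydroxy-2-[4-hydroxy-3-(hydroxymethyl)-5-(methoxymethoxy)phenyl]-4H-chromen-4-one
Product: 13 {5,7-diacetoxy-2-[4-acetoxy-3-(acetoxymethyl)-5-(methoxymethoxy)phenyl]-4-oxo-4H-chromen-8-yl}methyl acetate
Conditions: Ac2O (solvent), NaOAc (3 equiv), 110 °C
Reagents that add atoms: acetic anhydride, CC(=O)OC(C)=O
Why: Exhaustive O-acetylation combined with acetolysis of the phenolic Mannich base (N-acylation, then displacement of N,N-dimethylacetamide from the benzylic carbon by acetate), a classical conversion of o-(dialkylaminomethyl)phenols into o-acetoxybenzyl acetates, with the acetate buffer keeping the medium non-acidic for the MOM ether.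

Step 9
Reactants: 13 {5,7-diacetoxy-2-[4-acetoxy-3-(acetoxymethyl)-5-(methoxymethoxy)phenyl]-4-oxo-4H-chromen-8-yl}methyl acetate; 14 (2-methylprop-1-en-1-yl)boronic acid
Product: 17 3'-O-methoxymethyl epimedokoreanin B [5,7-dihydroxy-2-[4-hydroxy-3-(methoxymethoxy)-5-(3-methylbut-2-en-1-yl)phenyl]-8-(3-methylbut-2-en-1-yl)-4H-chromen-4-one], via triphenol 15 (not isolated), via bis(o-quinone methide) 16 (not isolated)
Conditions: 14 (6 equiv), Cs2CO3 (8 equiv), H2O (10 equiv), THF (0.02 M), degassed, 50 °C; aq. NaH2PO4 work-up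
Reagents that add atoms: none
Why: Carbonate and the small amount of water cleave the three aryl acetates to the phenoxides of 15; the O7 and O4' phenoxides then each push out the neighbouring benzylic acetate in a 1,4-elimination to an o-quinone methide (drawn together as 16, although the two methides may form and react one after the other), and the alkenylboronic acid, held as a boronate on the methide oxygen, passes its 2-methylprop-1-enyl group to the exocyclic CH2 through a six-membered transition state, which restores the phenol and forms C1''–C2'' and C1'''–C2'''. The closest known reaction type is the conjugate addition of alkenylboron reagents to o-quinone methides that are released by base from o-acyloxybenzyl acetates. No ring is closed and no stereocentre is formed. The selectivity needed is C–C bond formation at the exocyclic carbon in preference to capture by water, hydroxide or a phenoxide of a second molecule and to attack on the chromone; the oxygen-bound boronate makes the alkenyl transfer intramolecular, and the excess of 14, the limited water and the dilution suppress the other pathways. The MOM ether keeps O3' from forming a catechol boronate and from oxidation, and O5, freed in the same pot, stays in its chelate with C4=O.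

Step 10
Reactants: 17 3'-O-methoxymethyl epimedokoreanin B
Product: 18 epimedokoreanin B [5,7-dihydroxy-2-[3,4-dihydroxy-5-(3-methylbut-2-en-1-yl)phenyl]-8-(3-methylbut-2-en-1-yl)-4H-chromen-4-one]
Conditions: 3 M aq. HCl/MeOH (1:10), 40 °C
Reagents that add atoms: none
Why: Acid-catalysed methanolysis of the aryl methoxymethyl acetal, the usual way to unmask MOM-protected prenylflavonoids, in which dilute acid at mild temperature should leave the two o-prenylphenol units uncyclised.

Compound list
1 | 5-bromo-2-hydroxy-3-methoxybenzaldehyde (5-bromo-o-vanillin) | COc1cc(Br)cc(C=O)c1O | starting material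
2 | 5-bromo-2,3-dihydroxybenzaldehyde | O=Cc1cc(Br)cc(O)c1O | intermediate
3 | 5-bromo-3-(hydroxymethyl)benzene-1,2-diol | OCc1cc(Br)cc(O)c1O | intermediate
4 | 6-bromo-2,2-dimethyl-4H-1,3-benzodioxin-8-ol | CC1(C)OCc2cc(Br)cc(O)c2O1 | intermediate
5 | 6-bromo-8-(methoxymethoxy)-2,2-dimethyl-4H-1,3-benzodioxine | COCOc1cc(Br)cc2c1OC(C)(C)OC2 | intermediate
6 | [8-(methoxymethoxy)-2,2-dimethyl-4H-1,3-benzodioxin-6-yl]lithium (not isolated) | [Li]c1cc(OCOC)c2OC(C)(C)OCc2c1 | intermediate
7 | 8-(methoxymethoxy)-2,2-dimethyl-4H-1,3-benzodioxine-6-carboxylic acid | COCOc1cc(C(=O)O)cc2c1OC(C)(C)OC2 | intermediate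
8 | 2,4,6-trihydroxyacetophenone | CC(=O)c1c(O)cc(O)cc1O | starting material
9 | 8-(methoxymethoxy)-2,2-dimethyl-4H-1,3-benzodioxine-6-carbonyl chloride (not isolated) | COCOc1cc(C(Cl)=O)cc2c1OC(C)(C)OC2 | intermediate
10 | 1-[8-(methoxymethoxy)-2,2-dimethyl-4H-1,3-benzodioxin-6-yl]-3-(2,4,6-trihydroxyphenyl)propane-1,3-dione (not isolated) | COCOc1cc(C(=O)CC(=O)c2c(O)cc(O)cc2O)cc2c1OC(C)(C)OC2 | intermediate
11 | 5,7-dihydroxy-2-[4-hydroxy-3-(hydroxymethyl)-5-(methoxymethoxy)phenyl]-4H-chromen-4-one | COCOc1cc(-c2cc(=O)c3c(O)cc(O)cc3o2)cc(CO)c1O | intermediate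
12 | 8-[(dimethylamino)methyl]-5,7-dihydroxy-2-[4-hydroxy-3-(hydroxymethyl)-5-(methoxymethoxy)phenyl]-4H-chromen-4-one | CN(C)Cc1c(O)cc(O)c2c(=O)cc(-c3cc(CO)c(O)c(OCOC)c3)oc12 | intermediate
13 | {5,7-diacetoxy-2-[4-acetoxy-3-(acetoxymethyl)-5-(methoxymethoxy)phenyl]-4-oxo-4H-chromen-8-yl}methyl acetate | CC(=O)OCc1c(OC(C)=O)cc(OC(C)=O)c2c(=O)cc(-c3cc(COC(C)=O)c(OC(C)=O)c(OCOC)c3)oc12 | intermediate
14 | (2-methylprop-1-en-1-yl)boronic acid | CC(C)=CB(O)O | starting material
15 | {2-[3-(acetoxymethyl)-4-hydroxy-5-(methoxymethoxy)phenyl]-5,7-dihydroxy-4-oxo-4H-chromen-8-yl}methyl acetate (not isolated; present as its phenoxides) | CC(=O)OCc1c(O)cc(O)c2c(=O)cc(-c3cc(COC(C)=O)c(O)c(OCOC)c3)oc12 | intermediate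
16 | 5-hydroxy-2-[5-(methoxymethoxy)-3-methylidene-4-oxocyclohexa-1,5-dien-1-yl]-8-methylidene-4H-chromene-4,7(8H)-dione (not isolated) | C=C1C(=O)C=C(O)C2=C1OC(C3=CC(=C)C(=O)C(OCOC)=C3)=CC2=O | intermediate
17 | 3'-O-methoxymethyl epimedokoreanin B | CC(C)=CCc1c(O)cc(O)c2c(=O)cc(-c3cc(CC=C(C)C)c(O)c(OCOC)c3)oc12 | intermediate
18 | epimedokoreanin B (achiral) | CC(C)=CCc1cc(-c2cc(=O)c3c(O)cc(O)c(CC=C(C)C)c3o2)cc(O)c1O | target

Total step count: 10. Longest linear sequence: 10 steps (1 → 18); 8 enters at step 6 and 14 at step 9.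

Steps most likely to fail

1. Step 9. The methides may be captured by water or hydroxide, or by a phenoxide oxygen of a second molecule (oligomers). The electron-poor ring A phenoxide may expel its acetate too slowly, and the alkenylboronic acid may protodeboronate before it transfers. Fallback: the same two bonds are made without a methide, by palladium-catalysed cross-coupling of the benzylic acetates through η3-benzylpalladium intermediates. It sets out from 13, which is treated with 14, [Pd(η3-C3H5)(cod)]BF4, 1,5-bis(diphenylphosphino)pentane and anhydrous K2CO3 in toluene at 80 °C to give 5,7,4'-tri-O-acetyl-3'-O-methoxymethyl epimedokoreanin B F1. Methanolysis of the three aryl acetates (K2CO3, MeOH, rt) brings the route back at 17.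

2. Step 6. The acid chloride may acylate phenoxide oxygen instead of the enolate carbon or acylate twice. The mild acid may fail to complete the cyclodehydration, or it may erode the MOM ether along with the acetonide. Fallback: an acid-free chalcone route with a protected ring A, setting out from 5 and 8.
   - Bromine–lithium exchange of 5 and quenching with DMF gives 8-(methoxymethoxy)-2,2-dimethyl-4H-1,3-benzodioxine-6-carbaldehyde F2.
   - Benzylation of 8 (BnBr, K2CO3, acetone) gives 1-[2,4-bis(benzyloxy)-6-hydroxyphenyl]ethan-1-one F3.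
   - Claisen–Schmidt condensation of F2 and F3 (KOH, EtOH) gives (E)-1-[2,4-bis(benzyloxy)-6-hydroxyphenyl]-3-[8-(methoxymethoxy)-2,2-dimethyl-4H-1,3-benzodioxin-6-yl]prop-2-en-1-one F4.
   - NaOAc in refluxing EtOH closes F4 to racemic 5,7-bis(benzyloxy)-2-[8-(methoxymethoxy)-2,2-dimethyl-4H-1,3-benzodioxin-6-yl]chroman-4-one F5.
   - Iodine in pyridine at 90 °C dehydrogenates F5 to 5,7-bis(benzyloxy)-2-[8-(methoxymethoxy)-2,2-dimethyl-4H-1,3-benzodioxin-6-yl]-4H-chromen-4-one F6.
   - Hydrogenolysis (H2, Pd/C, EtOAc/MeOH) gives 5,7-dihydroxy-2-[8-(methoxymethoxy)-2,2-dimethyl-4H-1,3-benzodioxin-6-yl]-4H-chromen-4-one F7.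
   - Hydrolysis of the acetonide alone (AcOH/H2O, 40 °C) returns the route at 11.

3. Step 8. Displacement of the acylammonium group at the hindered, electron-poor C8 benzylic carbon may be sluggish, and prolonged heating in acetic anhydride may wear away the MOM ether. Fallback: the nitrogen is exchanged for acetate in two cold steps instead. It sets out from 12, which is acetylated at room temperature (Ac2O, pyridine, DMAP) to 5,7-diacetoxy-2-[4-acetoxy-3-(acetoxymethyl)-5-(methoxymethoxy)phenyl]-8-[(dimethylamino)methyl]-4H-chromen-4-one F8. Ethyl chloroformate in CH2Cl2 then cleaves the benzylic C–N bond (chloroformate dealkylation of a benzylic tertiary amine) to 5,7-diacetoxy-2-[4-acetoxy-3-(acetoxymethyl)-5-(methoxymethoxy)phenyl]-8-(chloromethyl)-4H-chromen-4-one F9. Substitution with KOAc in DMF at room temperature returns the route at 13.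

Further compounds
F1 | step 9 | 5,7,4'-tri-O-acetyl-3'-O-methoxymethyl epimedokoreanin B | CC(C)=CCc1c(OC(C)=O)cc(OC(C)=O)c2c(=O)cc(-c3cc(CC=C(C)C)c(OC(C)=O)c(OCOC)c3)oc12
F2 | step 6 | 8-(methoxymethoxy)-2,2-dimethyl-4H-1,3-benzodioxine-6-carbaldehyde | COCOc1cc(C=O)cc2c1OC(C)(C)OC2
F3 | step 6 | 1-[2,4-bis(benzyloxy)-6-hydroxyphenyl]ethan-1-one | CC(=O)c1c(O)cc(OCc2ccccc2)cc1OCc1ccccc1
F4 | step 6 | (E)-1-[2,4-bis(benzyloxy)-6-hydroxyphenyl]-3-[8-(methoxymethoxy)-2,2-dimethyl-4H-1,3-benzodioxin-6-yl]prop-2-en-1-one | COCOc1cc(/C=C/C(=O)c2c(O)cc(OCc3ccccc3)cc2OCc2ccccc2)cc2c1OC(C)(C)OC2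
F5 | step 6 | 5,7-bis(benzyloxy)-2-[8-(methoxymethoxy)-2,2-dimethyl-4H-1,3-benzodioxin-6-yl]chroman-4-one (racemic) | COCOc1cc(C2CC(=O)c3c(OCc4ccccc4)cc(OCc4ccccc4)cc3O2)cc2c1OC(C)(C)OC2
F6 | step 6 | 5,7-bis(benzyloxy)-2-[8-(methoxymethoxy)-2,2-dimethyl-4H-1,3-benzodioxin-6-yl]-4H-chromen-4-one | COCOc1cc(-c2cc(=O)c3c(OCc4ccccc4)cc(OCc4ccccc4)cc3o2)cc2c1OC(C)(C)OC2
F7 | step 6 | 5,7-dihydroxy-2-[8-(methoxymethoxy)-2,2-dimethyl-4H-1,3-benzodioxin-6-yl]-4H-chromen-4-one | COCOc1cc(-c2cc(=O)c3c(O)cc(O)cc3o2)cc2c1OC(C)(C)OC2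
F8 | step 8 | 5,7-diacetoxy-2-[4-acetoxy-3-(acetoxymethyl)-5-(methoxymethoxy)phenyl]-8-[(dimethylamino)methyl]-4H-chromen-4-one | CN(C)Cc1c(OC(C)=O)cc(OC(C)=O)c2c(=O)cc(-c3cc(COC(C)=O)c(OC(C)=O)c(OCOC)c3)oc12
F9 | step 8 | 5,7-diacetoxy-2-[4-acetoxy-3-(acetoxymethyl)-5-(methoxymethoxy)phenyl]-8-(chloromethyl)-4H-chromen-4-one | ClCc1c(OC(C)=O)cc(OC(C)=O)c2c(=O)cc(-c3cc(COC(C)=O)c(OC(C)=O)c(OCOC)c3)oc12
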